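**Retrosynthetic overview** (labdane numbering: ring A = C1–C5 and C10; ring B = C5–C10; chain C11–C15 with the C16 methyl on C9; C17 = CH2OH on C8)
- Feature used: rings A and B share the C5–C10 bond, with the C10 methyl anti to H-5 and syn to the C9 chain. This pattern is latent in an (E)-3-methyl-2-enoate C9=C10 (ester carbon = C11) joined through C1–C4 to an (E,E)-diene C5=C6–C7=C8–C17.
- Key disconnection: type 1 intramolecular Diels–Alder reaction forming C5–C10 and C8–C9; rings A and B are closed together, and no ring exists before this step.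
- Before it: methyl geranate supplies C9, C10, the C10 methyl and C1–C3. The C3–C4 bond and the C3 carbinol come from an asymmetric reverse prenylation, and the C6–C7 bond from Takai iodo-olefination and Suzuki–Miyaura coupling.
- After it: C11 ester to aldehyde, then a Wittig reaction with a chiral-pool C12–C15 ylide (brings C13). C17 is oxidised so that C6=C7 moves into conjugation as C7=C8, followed by 1,2-reduction and hydrogenation of C11=C12.

Key step: step 7

Assumption: methyl geranate is used free of its 2Z isomer and the bromo ester as the single S enantiomer; both, the allene and the alkenylboronate are taken as purchasable.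

**Route**

Step 1
Reactants: 1 methyl geranate
Product: 3 methyl (2E)-3-methyl-6-oxohex-2-enoate, via secondary ozonide 2 (not isolated)
Conditions: O3 (1 equiv, Sudan Red 7B end point), CH2Cl2, −78 °C; then PPh3, −78 °C → rt
Reagents that add atoms: ozone [O-][O+]=O
Why: Chemoselective ozonolysis: electrophilic ozone should cleave the electron-rich trisubstituted C6=C7 alkene much faster than the ester-conjugated C2=C3 alkene, whose E geometry later carries the C9/C10 relationship, and PPh3 reduces the ozonide to the aldehyde.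

Step 2
Reactants: 3 methyl (2E)-3-methyl-6-oxohex-2-enoate; 4 3-methylbuta-1,2-diene
Product: 7 methyl (2E,6R)-6-hydroxy-3,7,7-trimethylnona-2,8-dienoate, via B-prenyldiisopinocampheylborane 5 (not isolated), via diisopinocampheylborinate 6 (not isolated)
Conditions: (−)-Ipc2BH [from (+)-α-pinene and BH3·SMe2] and 4, THF, −25 → 0 °C; then 3, −78 °C; then NaBO3·4H2O, THF/H2O, rt
Reagents that add atoms: none
Why: Brown asymmetric allylboration in its reverse-prenylation form: hydroboration of the allene gives the prenylborane, which adds through a chair-like six-membered transition state with allylic transposition, so the gem-dimethyl carbon bonds to the aldehyde and the (−)-Ipc2B reagent should select the Si face to set the 6R carbinol (C3 of the target), the enoate being inert at −78 °C.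

Step 3
Reactants: 7 methyl (2E,6R)-6-hydroxy-3,7,7-trimethylnona-2,8-dienoate
Product: 8 methyl (2E,6R)-6-[(tert-butyldimethylsilyl)oxy]-3,7,7-trimethylnona-2,8-dienoate
Conditions: TBSOTf, 2,6-lutidine, CH2Cl2, −78 → 0 °C
Reagents that add atoms: tert-butyldimethylsilyl triflate CC(C)(C)[Si](C)(C)OS(=O)(=O)C(F)(F)F
Why: Silylation with a silyl triflate, needed because the secondary alcohol is flanked by a quaternary carbon; the stereocenter is not touched.

Step 4
Reactants: 8 methyl (2E,6R)-6-[(tert-butyldimethylsilyl)oxy]-3,7,7-trimethylnona-2,8-dienoate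
Product: 10 methyl (2E,6R)-6-[(tert-butyldimethylsilyl)oxy]-3,7,7-trimethyl-8-oxooct-2-enoate, via 8,9-diol 9 (not isolated)
Conditions: OsO4 (2 mol %), NMO, acetone/H2O, rt; then NaIO4, rt
Reagents that add atoms: N-methylmorpholine N-oxide C[N+]1([O-])CCOCC1; water O
Why: Catalytic OsO4/NMO dihydroxylation followed by periodate glycol cleavage: OsO4 should choose the isolated monosubstituted alkene over the electron-poor trisubstituted enoate, and the aldehyde formed has no α-hydrogen and so cannot epimerise or eliminate.

Step 5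
Reactants: 10 methyl (2E,6R)-6-[(tert-butyldimethylsilyl)oxy]-3,7,7-trimethyl-8-oxooct-2-enoate
Product: 11 methyl (2E,6R,8E)-6-[(tert-butyldimethylsilyl)oxy]-9-iodo-3,7,7-trimethylnona-2,8-dienoate
Conditions: CrCl2 (6 equiv), CHI3 (2 equiv), THF/dioxane, 0 °C → rt
Reagents that add atoms: iodoform IC(I)I
Why: Takai olefination: the gem-dichromium species formed from CHI3 and divalent chromium adds to the aldehyde and eliminates to the (E)-iodoalkene, with a high E preference expected for an α-quaternary aldehyde and the ester untouched.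

Step 6
Reactants: 11 methyl (2E,6R,8E)-6-[(tert-butyldimethylsilyl)oxy]-9-iodo-3,7,7-trimethylnona-2,8-dienoate; 12 (E)-3-(tert-butyldimethylsilyloxy)prop-1-enylboronic acid pinacol ester
Product: 13 methyl (2E,6R,8E,10E)-6,12-bis[(tert-butyldimethylsilyl)oxy]-3,7,7-trimethyldodeca-2,8,10-trienoate
Conditions: Pd(PPh3)4 (5 mol %), K3PO4, THF/H2O, 50 °C
Reagents that add atoms: none
Why: Suzuki–Miyaura coupling of an alkenyl iodide with an alkenylboronate under zerovalent palladium catalysis proceeds with retention at both alkenes and should give the (E,E)-diene, K3PO4 being mild enough for the methyl ester.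

Step 7
Reactants: 13 methyl (2E,6R,8E,10E)-6,12-bis[(tert-butyldimethylsilyl)oxy]-3,7,7-trimethyldodeca-2,8,10-trienoate
Product: 14 trans-fused Diels–Alder adduct (C6=C7; CO2Me on C9; CH2OTBS on C8; 3-OTBS)
Conditions: EtAlCl2 (1.1 equiv), CH2Cl2, −78 → 23 °C
Reagents that add atoms: none
Why: The Lewis-acid-bound enoate C9=C10 and the (E,E)-diene C5=C6–C7=C8 should combine in a concerted, asynchronous [4+2] cycloaddition that forms C5–C10 and C8–C9, the closest known reaction type being the alkylaluminium-chloride-promoted type 1 intramolecular Diels–Alder reaction of (E,E,E)-undeca-2,8,10-trienoates to trans-fused octalins. Ring B is formed as the new cyclohexene by the cycloaddition itself, and ring A is closed as a six-membered ring in the fused mode by the C1–C4 tether when C5–C10 forms. The syn relation of C11 and the C10 methyl comes from the (E)-enoate geometry and suprafacial addition, the anti relation of H-5 and the C10 methyl (trans fusion) from the transition state with the complexed ester under the diene and the tether exo, and the transient C8 configuration from the (E,E)-diene in the same endo array. The absolute sense at C5, C9 and C10 is relayed from C3: in the chair-like tether the silyloxy group next to the gem-dimethyl carbon should sit equatorial, which opens only one diene face. The step needs endo over exo selectivity and this facial selectivity; the first is secured by Lewis-acid complexation of the ester, the second by the 3R stereocenter, while the C4 gem-dimethyl group favours the folded conformer. Because the dienophile is β,β-disubstituted and a quaternary carbon forms next to C4, warming to room temperature is expected to be necessary.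

Step 8
Reactants: 14 trans-fused Diels–Alder adduct
Product: 15 C11 primary alcohol (CH2OH on C9)
Conditions: i-Bu2AlH (3 equiv), CH2Cl2, −78 → 0 °C
Reagents that add atoms: none
Why: Hydride reduction of the ester by i-Bu2AlH to the primary alcohol; alkenes and silyl ethers are inert, and full reduction is chosen because partial reduction of so hindered an ester is hard to stop cleanly.

Step 9
Reactants: 15 C11 primary alcohol
Product: 16 C11 aldehyde (CHO on C9)
Conditions: Dess–Martin periodinane, CH2Cl2, rt
Reagents that add atoms: none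
Why: Dess–Martin oxidation gives the aldehyde under non-basic conditions, so C9, which carries the equatorial and therefore more stable formyl group, should keep its configuration.

Step 10
Reactants: 17 methyl (3S)-4-bromo-3-methylbutanoate
Product: 18 [(2S)-4-methoxy-2-methyl-4-oxobutyl]triphenylphosphonium bromide
Conditions: PPh3, MeCN, reflux
Reagents that add atoms: triphenylphosphine c1ccc(cc1)P(c1ccccc1)c1ccccc1
Why: SN2 quaternisation of PPh3 by the primary bromide; the stereocenter is not involved.

Step 11
Reactants: 16 C11 aldehyde; 18 [(2S)-4-methoxy-2-methyl-4-oxobutyl]triphenylphosphonium bromide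
Product: 20 (11Z)-alkene with the full C11–C15 chain, via phosphorus ylide 19 (not isolated)
Conditions: 18, NaN(SiMe3)2, THF, −78 → 0 °C; then 16, −78 °C → rt
Reagents that add atoms: none
Why: Wittig olefination with a non-stabilised ylide made at low temperature forms C11=C12 (mainly Z, a geometry erased later); C13 comes from the chiral pool and is not acidic, and C9 carries the thermodynamically preferred equatorial substituent.

Step 12
Reactants: 20 (11Z)-alkene with the full C11–C15 chain
Product: 21 3,17-diol (C6=C7 and C11=C12 kept)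
Conditions: 48% aq. HF, MeCN, 0 °C → rt
Reagents that add atoms: none
Why: Acidic fluoride desilylation removes both silyl ethers, the hindered secondary one included, while the ester and the alkenes are stable to HF in MeCN.

Step 13
Reactants: 21 3,17-diol
Product: 23 conjugated C7-ene C17 aldehyde, via β,γ-unsaturated aldehyde 22 (not isolated)
Conditions: TEMPO (10 mol %), PhI(OAc)2, CH2Cl2, rt; then DBU, rt
Reagents that add atoms: none
Why: Oxoammonium (TEMPO) oxidation selects the primary C17 alcohol over the hindered secondary C3 alcohol, and DBU then moves C6=C7 into conjugation through the dienolate, which erases C8; C9–H is not acidified because C11 carries no carbonyl at this stage, so C9 should hold.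

Step 14
Reactants: 23 conjugated C7-ene C17 aldehyde
Product: 24 C7-ene 3,17-diol with C11=C12
Conditions: NaBH4, CeCl3·7H2O, MeOH, −20 °C
Reagents that add atoms: none
Why: Luche reduction: NaBH4 with CeCl3 delivers hydride 1,2 to the enal and leaves the methyl ester and the alkenes alone.

Step 15
Reactants: 24 C7-ene 3,17-diol with C11=C12
Product: 25 target CNP0313905.1
Conditions: H2 (1 atm), RhCl(PPh3)3 (10 mol %), benzene/EtOH, rt
Reagents that add atoms: none
Why: Homogeneous hydrogenation with RhCl(PPh3)3, which reduces 1,2-disubstituted alkenes far faster than trisubstituted ones, should saturate C11=C12 only and leave the C7=C8 allylic alcohol alkene; no stereocenter is formed.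

**Compound list**

1 | methyl geranate, methyl (2E)-3,7-dimethylocta-2,6-dienoate | COC(=O)/C=C(\C)CCC=C(C)C | starting material
2 | secondary ozonide, methyl (2E)-5-(5,5-dimethyl-1,2,4-trioxolan-3-yl)-3-methylpent-2-enoate | COC(=O)/C=C(\C)CCC1OOC(C)(C)O1 | intermediate
3 | methyl (2E)-3-methyl-6-oxohex-2-enoate | COC(=O)/C=C(\C)CCC=O | intermediate
4 | 3-methylbuta-1,2-diene | CC(C)=C=C | starting material
5 | B-(3-methylbut-2-en-1-yl)diisopinocampheylborane, (−)-Ipc series | CC(C)=CCB([C@@H]1C[C@@H]2C[C@H]([C@H]1C)C2(C)C)[C@@H]1C[C@@H]2C[C@H]([C@H]1C)C2(C)C | intermediate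
6 | diisopinocampheylborinate of alcohol 7 (O–B bond at C6) | COC(=O)/C=C(\C)CC[C@@H](OB([C@@H]1C[C@@H]2C[C@H]([C@H]1C)C2(C)C)[C@@H]1C[C@@H]2C[C@H]([C@H]1C)C2(C)C)C(C)(C)C=C | intermediate
7 | methyl (2E,6R)-6-hydroxy-3,7,7-trimethylnona-2,8-dienoate | COC(=O)/C=C(\C)CC[C@@H](O)C(C)(C)C=C | intermediate
8 | methyl (2E,6R)-6-[(tert-butyldimethylsilyl)oxy]-3,7,7-trimethylnona-2,8-dienoate | COC(=O)/C=C(\C)CC[C@@H](O[Si](C)(C)C(C)(C)C)C(C)(C)C=C | intermediate
9 | methyl (2E,6R)-6-[(tert-butyldimethylsilyl)oxy]-8,9-dihydroxy-3,7,7-trimethylnon-2-enoate (both C8 epimers) | COC(=O)/C=C(\C)CC[C@@H](O[Si](C)(C)C(C)(C)C)C(C)(C)C(O)CO | intermediate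
10 | methyl (2E,6R)-6-[(tert-butyldimethylsilyl)oxy]-3,7,7-trimethyl-8-oxooct-2-enoate | COC(=O)/C=C(\C)CC[C@@H](O[Si](C)(C)C(C)(C)C)C(C)(C)C=O | intermediate
11 | methyl (2E,6R,8E)-6-[(tert-butyldimethylsilyl)oxy]-9-iodo-3,7,7-trimethylnona-2,8-dienoate | COC(=O)/C=C(\C)CC[C@@H](O[Si](C)(C)C(C)(C)C)C(C)(C)/C=C/I | intermediate
12 | tert-butyldimethyl{[(2E)-3-(4,4,5,5-tetramethyl-1,3,2-dioxaborolan-2-yl)prop-2-en-1-yl]oxy}silane | CC(C)(C)[Si](C)(C)OC/C=C/B1OC(C)(C)C(C)(C)O1 | starting material
13 | methyl (2E,6R,8E,10E)-6,12-bis[(tert-butyldimethylsilyl)oxy]-3,7,7-trimethyldodeca-2,8,10-trienoate | COC(=O)/C=C(\C)CC[C@@H](O[Si](C)(C)C(C)(C)C)C(C)(C)/C=C/C=C/CO[Si](C)(C)C(C)(C)C | intermediate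
14 | methyl 6-[(tert-butyldimethylsilyl)oxy]-2-{[(tert-butyldimethylsilyl)oxy]methyl}-5,5,8a-trimethyl-1,2,4a,5,6,7,8,8a-octahydronaphthalene-1-carboxylate; 6R; trans ring fusion (H-4a anti to the 8a-methyl); CO2Me, CH2OTBS, 8a-methyl and 6-OTBS all on one face | COC(=O)[C@@H]1[C@H](CO[Si](C)(C)C(C)(C)C)C=C[C@@H]2C(C)(C)[C@H](O[Si](C)(C)C(C)(C)C)CC[C@@]12C | intermediate
15 | as 14 with CH2OH in place of CO2Me at C1 of the octalin (C11 alcohol), same configuration | OC[C@@H]1[C@H](CO[Si](C)(C)C(C)(C)C)C=C[C@@H]2C(C)(C)[C@H](O[Si](C)(C)C(C)(C)C)CC[C@@]12C | intermediate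
16 | as 14 with CHO in place of CO2Me at C1 of the octalin (C11 aldehyde), same configuration | O=C[C@@H]1[C@H](CO[Si](C)(C)C(C)(C)C)C=C[C@@H]2C(C)(C)[C@H](O[Si](C)(C)C(C)(C)C)CC[C@@]12C | intermediate
17 | methyl (3S)-4-bromo-3-methylbutanoate | COC(=O)C[C@H](C)CBr | starting material
18 | [(2S)-4-methoxy-2-methyl-4-oxobutyl]triphenylphosphonium bromide | COC(=O)C[C@H](C)C[P+](c1ccccc1)(c1ccccc1)c1ccccc1.[Br-] | intermediate
19 | methyl (3S)-3-methyl-4-(triphenyl-λ5-phosphanylidene)butanoate (ylide) | COC(=O)C[C@H](C)C=P(c1ccccc1)(c1ccccc1)c1ccccc1 | intermediate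
20 | methyl (3S,4Z)-3-methyl-5-(octalin-1-yl)pent-4-enoate, the octalin being that of 14 (6-OTBS, 2-CH2OTBS, C3=C4 ring alkene, same configuration) | COC(=O)C[C@H](C)/C=C\[C@@H]1[C@H](CO[Si](C)(C)C(C)(C)C)C=C[C@@H]2C(C)(C)[C@H](O[Si](C)(C)C(C)(C)C)CC[C@@]12C | intermediate
21 | as 20 with both silyl ethers replaced by OH (3,17-diol by labdane numbering) | COC(=O)C[C@H](C)/C=C\[C@@H]1[C@H](CO)C=C[C@@H]2C(C)(C)[C@H](O)CC[C@@]12C | intermediate
22 | as 21 with CHO in place of CH2OH on C8 (β,γ-unsaturated aldehyde, C6=C7) | COC(=O)C[C@H](C)/C=C\[C@@H]1[C@H](C=O)C=C[C@@H]2C(C)(C)[C@H](O)CC[C@@]12C | intermediate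
23 | methyl (3S,4Z)-5-[(1S,4aS,6R,8aR)-2-formyl-6-hydroxy-5,5,8a-trimethyl-1,4,4a,5,6,7,8,8a-octahydronaphthalen-1-yl]-3-methylpent-4-enoate (conjugated C7-ene aldehyde) | COC(=O)C[C@H](C)/C=C\[C@@H]1C(C=O)=CC[C@@H]2C(C)(C)[C@H](O)CC[C@@]12C | intermediate
24 | methyl (3S,4Z)-5-[(1S,4aS,6R,8aR)-6-hydroxy-2-(hydroxymethyl)-5,5,8a-trimethyl-1,4,4a,5,6,7,8,8a-octahydronaphthalen-1-yl]-3-methylpent-4-enoate | COC(=O)C[C@H](C)/C=C\[C@@H]1C(CO)=CC[C@@H]2C(C)(C)[C@H](O)CC[C@@]12C | intermediate
25 | methyl (3R)-5-[(1S,4aS,6R,8aS)-6-hydroxy-2-(hydroxymethyl)-5,5,8a-trimethyl-1,4,4a,5,6,7,8,8a-octahydronaphthalen-1-yl]-3-methylpentanoate (CNP0313905.1) | COC(=O)C[C@H](C)CC[C@@H]1C(CO)=CC[C@@H]2C(C)(C)[C@H](O)CC[C@@]12C | target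

**Step count and risks**

Total steps: 15. Longest linear sequence: 14 (steps 1–9 and 11–15 from methyl geranate; step 10 is the side branch).

Steps most likely to fail:

Step 7 (key cycloaddition). The cycloaddition may be too slow at the β,β-disubstituted ester dienophile, so that the Lewis acid ionises the dienyl silyl ether first. The exo (cis-fused) mode or the other diene face may also compete. The fallback changes the activating group; it sets out from 13 and comes back to the route at 16. Compound 13 is reduced with i-Bu2AlH (CH2Cl2, −78 °C) to the trienol F1. MnO2 (CH2Cl2, rt) should oxidise this without loss of alkene geometry to the trienal F2. Me2AlCl (CH2Cl2, −78 → −30 °C) should then close the same two bonds on the much more electrophilic enal, at a temperature where the silyl ethers are inert and the endo preference is larger. The adduct is aldehyde 16, so steps 8 and 9 fall away.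

Step 11 (Wittig reaction). The basic ylide may enolise the hindered α-branched aldehyde instead of adding to it, and the ester-bearing ylide may condense with itself on warming. The fallback is a Julia–Kocienski olefination; it sets out from 16 and 17 and comes back to the route at 25. Compound 17 with 1-phenyl-1H-tetrazole-5-thiol and K2CO3 (acetone, rt) gives the sulfide F3. H2O2 with (NH4)6Mo7O24·4H2O (EtOH) gives the sulfone F4. F4 with KN(SiMe3)2 in the presence of 16 (THF, −78 °C) should give mainly the (E)-alkene F5. F5 is taken through the conditions of steps 12 to 14, giving the E-diol F6, the β,γ-unsaturated E-aldehyde F7 (not isolated), the E-enal F8 and the E-allylic diol F9. Hydrogenation as in step 15 removes the alkene geometry and gives 25.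

Step 15 (chemoselective hydrogenation). Hydrogen delivery to the hindered cis C11=C12 bond may be slow, and forcing it may reduce or shift the C7=C8 allylic alcohol alkene. The fallback is a metal-free reduction; it sets out from 24 and comes back at 25. Diimide, generated from 2-nitrobenzenesulfonylhydrazide and Et3N (CH2Cl2, rt), transfers H2 in a concerted way and selects by degree of alkene substitution, so the trisubstituted ring alkene should survive. It makes no new compound.

Further compounds
F1 | step 7 | (2E,6R,8E,10E)-6,12-bis[(tert-butyldimethylsilyl)oxy]-3,7,7-trimethyldodeca-2,8,10-trien-1-ol | OC/C=C(\C)CC[C@@H](O[Si](C)(C)C(C)(C)C)C(C)(C)/C=C/C=C/CO[Si](C)(C)C(C)(C)C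
F2 | step 7 | (2E,6R,8E,10E)-6,12-bis[(tert-butyldimethylsilyl)oxy]-3,7,7-trimethyldodeca-2,8,10-trienal | O=C/C=C(\C)CC[C@@H](O[Si](C)(C)C(C)(C)C)C(C)(C)/C=C/C=C/CO[Si](C)(C)C(C)(C)C
F3 | step 11 | methyl (3S)-3-methyl-4-[(1-phenyl-1H-tetrazol-5-yl)sulfanyl]butanoate | COC(=O)C[C@H](C)CSc1nnnn1-c1ccccc1
F4 | step 11 | methyl (3S)-3-methyl-4-[(1-phenyl-1H-tetrazol-5-yl)sulfonyl]butanoate | COC(=O)C[C@H](C)CS(=O)(=O)c1nnnn1-c1ccccc1
F5 | step 11 | (4E)-isomer of 20 | COC(=O)C[C@H](C)/C=C/[C@@H]1[C@H](CO[Si](C)(C)C(C)(C)C)C=C[C@@H]2C(C)(C)[C@H](O[Si](C)(C)C(C)(C)C)CC[C@@]12C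
F6 | step 11 | (4E)-isomer of 21 | COC(=O)C[C@H](C)/C=C/[C@@H]1[C@H](CO)C=C[C@@H]2C(C)(C)[C@H](O)CC[C@@]12C
F7 | step 11 | (4E)-isomer of 22 | COC(=O)C[C@H](C)/C=C/[C@@H]1[C@H](C=O)C=C[C@@H]2C(C)(C)[C@H](O)CC[C@@]12C
F8 | step 11 | (4E)-isomer of 23 | COC(=O)C[C@H](C)/C=C/[C@@H]1C(C=O)=CC[C@@H]2C(C)(C)[C@H](O)CC[C@@]12C
F9 | step 11 | (4E)-isomer of 24 | COC(=O)C[C@H](C)/C=C/[C@@H]1C(CO)=CC[C@@H]2C(C)(C)[C@H](O)CC[C@@]12C
F0 | step 15 | none | none
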